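**Retrosynthetic overview**

1. Glaucolide A ⇐ peracid epoxidation of the E-4,5-olefin (last step); the 13-acetoxy-7(11)-ene butenolide ⇐ acetylative 1,3-transposition of a 7-hydroxy-11(13)-methylene lactone, itself from an intramolecular Morita–Baylis–Hillman closure of a C6 acrylate onto a C7 ketone.
2. The 1-oxo-10α-hydroxy unit ⇐ ketohydroxylation of the E-1(10)-olefin of a germacra-1(10),4-diene, whose C14 methyl comes from an enol triflate.
3. Ten-membered ring ⇐ anionic oxy-Cope rearrangement of a trans-1-vinyl-2-isopropenylcyclohexanol (C2–C3 formed, C5–C10 broken), the enolate trapped as the triflate.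
4. Cyclohexane ⇐ intramolecular carbonyl-ene cyclisation of a ribose-derived aldehyde carrying a prenyl-type olefin.
5. C6 and C8 (and the sacrificial C7) ⇐ 2,3-O-isopropylidene-D-ribono-1,4-lactone. Ring order: cyclohexane → cyclodecadiene → butenolide → epoxide.

Assumption: locants C1–C15 used for intermediates are those of the germacrane skeleton of the target (C9 = lactone carbonyl carbon of 1; C8, C7, C6, C5 = ribonic C2, C3, C4, C5); α is the ring face that carries O6 and O8 in the target.

**Route**

Step 1
Reactants: 1 2,3-O-isopropylidene-D-ribono-1,4-lactone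
Product: 2 2,3-O-isopropylidene-D-ribo-pentodialdono-1,4-lactone (C5 aldehyde)
Conditions: DMP, CH2Cl2, 0 °C → rt; used crude
Reagents that add atoms: none
Why: Dess–Martin oxidation of the only free (primary) alcohol under non-basic conditions leaves the α-stereocentre untouched.

Step 2
Reactants: 2 C5 aldehyde
Product: 3 5,6,7-trideoxy-6-methyl-2,3-O-isopropylidene-D-ribo-hept-5-enono-1,4-lactone
Conditions: i-PrPPh3I, n-BuLi, THF, 0 °C; then 2, −78 → 0 °C
Reagents that add atoms: isopropyltriphenylphosphonium iodide, CC(C)[P+](c1ccccc1)(c1ccccc1)c1ccccc1.[I-]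
Why: Wittig olefination with the non-stabilised isopropylidene ylide is much faster at the aldehyde than at the lactone and installs the Me2C=CH unit (future C4/C5/C15 and ene donor) without epimerising C6 at low temperature.

Step 3
Reactants: 3 alkenyl lactone
Product: 4 5,6,7-trideoxy-6-methyl-2,3-O-isopropylidene-D-ribo-hept-5-enofuranose (lactol; anomer mixture)
Conditions: DIBAL-H, CH2Cl2, −78 °C; Rochelle salt work-up
Reagents that add atoms: none
Why: Controlled DIBAL half-reduction of a γ-lactone stops at the lactol through the stable aluminium hemiacetal.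

Step 4
Reactants: 4 lactol
Product: 6 C6-O-TBS methyl enol ether (E/Z mixture), via hydroxy enol ether 5 (not isolated)
Conditions: MeOCH2PPh3Cl, KOtBu, THF, 0 °C → rt; then imidazole, TBSCl, DMF, rt
Reagents that add atoms: (methoxymethyl)triphenylphosphonium chloride, COC[P+](c1ccccc1)(c1ccccc1)c1ccccc1.[Cl-]; tert-butyldimethylsilyl chloride, CC(C)(C)[Si](C)(C)Cl
Why: Wittig methoxymethylenation of the open hydroxy-aldehyde form adds C10 and turns the lactol carbon into the future C9 methylene, and the liberated C6 hydroxyl is silylated in the same flask.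

Step 5
Reactants: 6 silylated enol ether
Product: 7 C10 aldehyde (6-O-TBS; 7,8-O-isopropylidene; D-ribo)
Conditions: Hg(OAc)2, THF/H2O, 0 °C; then aq. KI
Reagents that add atoms: water, O
Why: Mercury-assisted hydrolysis of the methyl enol ether is near-neutral, so the acetonide, the silyl ether and the β-alkoxy aldehyde survive.

Step 6
Reactants: 7 aldehyde
Product: 8 cyclohexanol (C5–C10 ring; O6, O7, O8 all α; isopropenyl at C5 β; 10-OH α)
Conditions: Me2AlCl (2 equiv), CH2Cl2, −78 → −30 °C
Reagents that add atoms: none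
Why: Lewis-acid-promoted intramolecular carbonyl-ene reaction (the citronellal → isopulegol manifold) closes C5–C10 through a chair in which O6 and O8 are equatorial, so the ribose centres place the new isopropenyl and hydroxyl groups equatorial and mutually trans.

Step 7
Reactants: 8 cyclohexanol
Product: 9 cyclohexanone (C10 ketone)
Conditions: DMP, pyridine, CH2Cl2, 0 °C
Reagents that add atoms: none
Why: Buffered Dess–Martin oxidation gives the α-isopropenyl ketone without epimerisation, conjugation or β-elimination of the silyloxy group.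

Step 8
Reactants: 9 cyclohexanone
Product: 10 10-vinyl carbinol (vinyl α and trans to the isopropenyl group; OH β)
Conditions: CH2=CHMgBr, CeCl3, THF, −78 °C
Reagents that add atoms: vinylmagnesium bromide, C=C[Mg]Br
Why: The non-basic organocerium reagent adds 1,2 without enolisation, and equatorial attack away from the neighbouring isopropenyl group gives the trans-1,2-dialkenyl carbinol needed for a chair oxy-Cope.

Step 9
Reactants: 10 divinyl carbinol
Product: 13 ten-membered enol triflate (E-4,5-olefin; C9 and C2 trans across C10=C1), via potassium alkoxide 11 (not isolated), via potassium enolate 12 (not isolated)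
Conditions: KH, 18-crown-6, THF, 0 °C → rt; then PhNTf2, −78 → 0 °C
Reagents that add atoms: N-phenyl-bis(trifluoromethanesulfonimide), O=S(=O)(N(c1ccccc1)S(=O)(=O)C(F)(F)F)C(F)(F)F
Why: Anionic oxy-Cope [3,3]-sigmatropic rearrangement through the chair transition state forms C2–C3, breaks C5–C10 and gives the E-4,5-olefin and a single regio- and geometrically defined enolate, which is O-triflated before it can equilibrate.

Step 10
Reactants: 13 enol triflate
Product: 14 6α-(tert-butyldimethylsilyloxy)-7α,8α-(isopropylidenedioxy)-11,12,13-trinorgermacra-1(10)E,4E-diene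
Conditions: MeMgBr, Fe(acac)3 (5 mol %), THF/NMP, −30 °C
Reagents that add atoms: methylmagnesium bromide, C[Mg]Br
Why: Iron-catalysed cross-coupling of the alkenyl triflate with the methyl Grignard reagent proceeds with retention of olefin geometry and installs C14.

Step 11
Reactants: 14 diene
Product: 15 10α-hydroxy-1-oxo-6α-(tert-butyldimethylsilyloxy)-7α,8α-(isopropylidenedioxy)-11,12,13-trinorgermacr-4E-ene
Conditions: RuCl3 (1 mol %), Oxone, NaHCO3, EtOAc/MeCN/H2O, rt
Reagents that add atoms: potassium peroxymonosulfate (Oxone), [K+].[O-]S(=O)(=O)OO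
Why: Ruthenium-tetroxide-catalysed ketohydroxylation adds syn to the exposed outer face of the more electron-rich, unhindered 1(10)-olefin (the 4,5-olefin is shielded and deactivated by the allylic silyl ether), so the ring conformation fixed by C6–C8 sets C10 with the hydroxyl α and C1 becomes the ketone.

Step 12
Reactants: 15 ketol acetonide
Product: 16 7α,8α-diol (6α-OTBS retained)
Conditions: CeCl3·7H2O, (CO2H)2 (cat.), MeCN, rt
Reagents that add atoms: none
Why: Mild Lewis-acid hydrolysis removes the isopropylidene acetal while the secondary TBS ether and the tertiary ketol survive.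

Step 13
Reactants: 16 diol
Product: 17 8α-methacrylate (7α-OH free)
Conditions: methacrylic anhydride (1.05 equiv), Et3N, DMAP (cat.), CH2Cl2, −40 °C
Reagents that add atoms: methacrylic anhydride, CC(=C)C(=O)OC(=O)C(C)=C
Why: Kinetic acylation takes the less hindered C8 hydroxyl (next to CH2) over the C7 hydroxyl, which is shielded by the bulky C6 silyl ether, and over the tertiary C10 hydroxyl.

Step 14
Reactants: 17 hydroxy methacrylate
Product: 18 7-ketone
Conditions: DMP, pyridine, CH2Cl2, 0 °C
Reagents that add atoms: none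
Why: Dess–Martin oxidation of the only secondary alcohol gives the C7 ketone (removing the sacrificial C7 stereocentre) without touching the tertiary ketol.

Step 15
Reactants: 18 silyloxy ketone
Product: 19 6α-hydroxy-7-ketone
Conditions: HF·pyridine, THF/pyridine, 0 °C
Reagents that add atoms: none
Why: Acidic fluoride desilylation frees the C6 hydroxyl without the base-mediated epimerisation that the doubly activated C6–H would otherwise risk.

Step 16
Reactants: 19 α-hydroxy ketone
Product: 20 6α-acrylate
Conditions: CH2=CHCOCl, i-Pr2NEt, CH2Cl2, −40 °C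
Reagents that add atoms: acryloyl chloride, C=CC(=O)Cl
Why: O-acylation of the only reactive (secondary) hydroxyl brings in C11, C12 and C13; the tertiary C10 hydroxyl does not react at this temperature.

Step 17
Reactants: 20 keto acrylate
Product: 21 7ξ,10α-dihydroxy-8α-methacryloyloxy-1-oxogermacra-4E,11(13)-dien-6α,12-olide
Conditions: PMe3 (0.3 equiv), CH2Cl2/t-BuOH, 0 °C → rt
Reagents that add atoms: none
Why: Intramolecular Morita–Baylis–Hillman reaction: the phosphine adds to the acrylate (the α-substituted methacrylate is inert) and the resulting enolate closes the five-membered lactone onto the activated α,α'-dioxygenated C7 ketone; the new C7 carbinol configuration is inconsequential.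

Step 18
Reactants: 21 hydroxy methylene lactone
Product: 22 10α,13-diacetoxy-8α-methacryloyloxy-1-oxogermacra-4E,7(11)-dien-6α,12-olide
Conditions: Ac2O, DMAP, Et3N, toluene, 60 °C
Reagents that add atoms: acetic anhydride, CC(=O)OC(C)=O
Why: Both tertiary hydroxyls are acetylated and the tertiary allylic C7 acetate undergoes the DMAP-mediated 1,3-acyloxy shift typical of Baylis–Hillman acetates (formally a [3,3] transposition) to the more stable tetrasubstituted conjugated butenolide with the primary C13 acetate.

Step 19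
Reactants: 22 4,5-olefin
Product: 23 glaucolide A
Conditions: mCPBA, Na2HPO4, CH2Cl2, 0 °C
Reagents that add atoms: meta-chloroperoxybenzoic acid, OOC(=O)c1cccc(Cl)c1
Why: Prilezhaev epoxidation of the only electron-rich olefin occurs on its outer face, syn to O6 (H6 eclipses the olefin to avoid A(1,3) strain with C15 and the ring blocks the other face, as in costunolide → parthenolide), giving the trans 4α,5β-epoxide.

**Compound list**

1 | 2,3-O-isopropylidene-D-ribono-1,4-lactone | O=C1[C@@H]2OC(C)(C)O[C@@H]2[C@@H](CO)O1 | starting material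
2 | 2,3-O-isopropylidene-D-ribo-pentodialdono-1,4-lactone | O=C1[C@@H]2OC(C)(C)O[C@@H]2[C@@H](C=O)O1 | intermediate
3 | 5,6,7-trideoxy-6-methyl-2,3-O-isopropylidene-D-ribo-hept-5-enono-1,4-lactone | O=C1[C@@H]2OC(C)(C)O[C@@H]2[C@@H](C=C(C)C)O1 | intermediate
4 | 5,6,7-trideoxy-6-methyl-2,3-O-isopropylidene-D-ribo-hept-5-enofuranose (anomer mixture) | OC1[C@@H]2OC(C)(C)O[C@@H]2[C@@H](C=C(C)C)O1 | intermediate
5 | hydroxy enol ether MeO–C10H=C9H–C8–C7–C6(OH)–C5H=C4Me2, 7,8-O-isopropylidene, D-ribo, E/Z mixture | COC=C[C@@H]1OC(C)(C)O[C@@H]1[C@H](O)C=C(C)C | intermediate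
6 | 6-O-TBS ether of 5 | COC=C[C@@H]1OC(C)(C)O[C@@H]1[C@H](O[Si](C)(C)C(C)(C)C)C=C(C)C | intermediate
7 | C10 aldehyde, 6-O-TBS, 7,8-O-isopropylidene, D-ribo | O=CC[C@@H]1OC(C)(C)O[C@@H]1[C@H](O[Si](C)(C)C(C)(C)C)C=C(C)C | intermediate
8 | cyclohexanol (ring C5–C10): 6α-OTBS, 7α,8α-isopropylidenedioxy, 5β-isopropenyl, 10α-OH | O[C@@H]1C[C@@H]2OC(C)(C)O[C@@H]2[C@H](O[Si](C)(C)C(C)(C)C)[C@H]1C(C)=C | intermediate
9 | corresponding C10 cyclohexanone | O=C1C[C@@H]2OC(C)(C)O[C@@H]2[C@H](O[Si](C)(C)C(C)(C)C)[C@H]1C(C)=C | intermediate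
10 | 10α-vinyl-10β-hydroxy carbinol (vinyl trans to the 5β-isopropenyl group) | C=C[C@]1(O)C[C@@H]2OC(C)(C)O[C@@H]2[C@H](O[Si](C)(C)C(C)(C)C)[C@H]1C(C)=C | intermediate
11 | potassium alkoxide of 10 | C=C[C@]1([O-])C[C@@H]2OC(C)(C)O[C@@H]2[C@H](O[Si](C)(C)C(C)(C)C)[C@H]1C(C)=C.[K+] | intermediate
12 | potassium enolate of the ring-expanded cyclodec-4E-en-10-one (C9 and C2 trans across C10=C1) | CC1(C)O[C@H]2C/C([O-])=C/CC/C(C)=C/[C@@H](O[Si](C)(C)C(C)(C)C)[C@H]2O1.[K+] | intermediate
13 | corresponding C10 enol triflate | CC1(C)O[C@H]2C/C(OS(=O)(=O)C(F)(F)F)=C/CC/C(C)=C/[C@@H](O[Si](C)(C)C(C)(C)C)[C@H]2O1 | intermediate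
14 | 6α-(TBSO)-7α,8α-(isopropylidenedioxy)-11,12,13-trinorgermacra-1(10)E,4E-diene | CC1(C)O[C@H]2C/C(C)=C/CC/C(C)=C/[C@@H](O[Si](C)(C)C(C)(C)C)[C@H]2O1 | intermediate
15 | 10α-hydroxy-1-oxo-6α-(TBSO)-7α,8α-(isopropylidenedioxy)-11,12,13-trinorgermacr-4E-ene | CC1(C)O[C@H]2C[C@@](C)(O)C(=O)CC/C(C)=C/[C@@H](O[Si](C)(C)C(C)(C)C)[C@H]2O1 | intermediate
16 | 7α,8α,10α-trihydroxy-1-oxo-6α-(TBSO)-11,12,13-trinorgermacr-4E-ene | O[C@H]1C[C@@](C)(O)C(=O)CC/C(C)=C/[C@@H](O[Si](C)(C)C(C)(C)C)[C@H]1O | intermediate
17 | 8α-methacrylate of 16 | C=C(C)C(=O)O[C@H]1C[C@@](C)(O)C(=O)CC/C(C)=C/[C@@H](O[Si](C)(C)C(C)(C)C)[C@H]1O | intermediate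
18 | 10α-hydroxy-8α-methacryloyloxy-6α-(TBSO)-11,12,13-trinorgermacr-4E-ene-1,7-dione | C=C(C)C(=O)O[C@H]1C[C@@](C)(O)C(=O)CC/C(C)=C/[C@@H](O[Si](C)(C)C(C)(C)C)C1=O | intermediate
19 | 6α,10α-dihydroxy-8α-methacryloyloxy-11,12,13-trinorgermacr-4E-ene-1,7-dione | C=C(C)C(=O)O[C@H]1C[C@@](C)(O)C(=O)CC/C(C)=C/[C@@H](O)C1=O | intermediate
20 | 6α-acrylate of 19 | C=C(C)C(=O)O[C@H]1C[C@@](C)(O)C(=O)CC/C(C)=C/[C@@H](OC(=O)C=C)C1=O | intermediate
21 | 7ξ,10α-dihydroxy-8α-methacryloyloxy-1-oxogermacra-4E,11(13)-dien-6α,12-olide (C7 epimers both usable) | C=C(C)C(=O)O[C@H]1C[C@@](C)(O)C(=O)CC/C(C)=C/[C@H]2OC(=O)C(=C)C12O | intermediate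
22 | 10α,13-diacetoxy-8α-methacryloyloxy-1-oxogermacra-4E,7(11)-dien-6α,12-olide | C=C(C)C(=O)O[C@H]1C[C@@](C)(OC(C)=O)C(=O)CC/C(C)=C/[C@H]2OC(=O)C(COC(C)=O)=C12 | intermediate
23 | glaucolide A | C=C(C)C(=O)O[C@H]1C[C@@](C)(OC(C)=O)C(=O)CC[C@@]2(C)O[C@@H]2[C@H]2OC(=O)C(COC(C)=O)=C12 | target

**Step count and risks**

Total steps: 19. Longest linear sequence: 19 (fully linear from 1).

The three steps most likely to fail:

Step 11 (ketohydroxylation of 14): the reagent may not discriminate cleanly between the two trisubstituted olefins or may over-oxidise, and the C10 configuration rests on conformational control rather than on a neighbouring group. The fallback sets out from diene 14: catalytic OsO4 with N-methylmorpholine N-oxide (1.1 equiv) in acetone/water at 0 °C dihydroxylates the unhindered 1(10)-olefin from its outer face to give the 1β,10α-diol of the 6α-silyloxy-7α,8α-acetonide F1. Dess–Martin oxidation of its secondary C1 hydroxyl (the tertiary one is inert) then comes back to the route at ketol 15.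

Step 13 (mono-methacrylation of 16): discrimination between the C8 and C7 hydroxyls is steric only and acyl migration is possible. The fallback sets out from diol 16: heating with Bu2SnO in toluene with removal of water gives the 7α,8α-O-dibutylstannylene acetal F2, whose less hindered, tin-activated O8 is acylated by methacryloyl chloride at 0 °C. Aqueous work-up releases the C7 hydroxyl and comes back to the route at 17.

Step 17 (intramolecular Morita–Baylis–Hillman closure of 20): addition to a hindered ketone may be slow or reversible, and the basic catalyst could epimerise C6 or C8. The fallback sets out from acrylate 20: conjugate addition of PhSeLi in THF at −78 °C generates the ester enolate, which closes onto the C7 ketone (Michael–aldol) to give the 13-phenylselanyl β-hydroxy lactone F3. Oxidation with H2O2/pyridine at 0 °C gives the selenoxide F4, whose syn-elimination at room temperature comes back to the route at 21.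

Further compounds
F1 | step 11 | 6α-(tert-butyldimethylsilyloxy)-7α,8α-(isopropylidenedioxy)-11,12,13-trinorgermacr-4E-ene-1β,10α-diol | CC1(C)O[C@H]2C[C@@](C)(O)[C@H](O)CC/C(C)=C/[C@@H](O[Si](C)(C)C(C)(C)C)[C@H]2O1
F2 | step 13 | 7α,8α-O-dibutylstannylene acetal of diol 16 | CCCC[Sn]1(CCCC)O[C@H]2C[C@@](C)(O)C(=O)CC/C(C)=C/[C@@H](O[Si](C)(C)C(C)(C)C)[C@H]2O1
F3 | step 17 | 7ξ,10α-dihydroxy-8α-methacryloyloxy-1-oxo-13-(phenylselanyl)germacr-4E-en-6α,12-olide (11ξ) | C=C(C)C(=O)O[C@H]1C[C@@](C)(O)C(=O)CC/C(C)=C/[C@H]2OC(=O)C(C[Se]c3ccccc3)C12O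
F4 | step 17 | selenoxide of F3 | C=C(C)C(=O)O[C@H]1C[C@@](C)(O)C(=O)CC/C(C)=C/[C@H]2OC(=O)C(C[Se](=O)c3ccccc3)C12O
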